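## Analysis of the target

Target 20 is a 1-aryl-1,2-dihydronaphthalene. Ring A is the fused benzene ring (C4a, C5–H, C6–OH, C7–OH, C8–OMe, C8a), ring B the partly saturated ring (sp3 C1 and C2, C3=C4), ring C the 3,4-dihydroxy-2-methoxyphenyl group on C1, and C2 and C3 each carry a 4-hydroxybenzoyl group. The two stereocentres are adjacent, C1 (R) and C2 (R), and the SMILES places H1 and H2 on the same face, so the C1 aryl and the C2 aroyl group are cis. This is expected to be the less stable epimer: the peri C8–OMe pushes the C1 aryl pseudoaxial, A(1,2) strain with the C3 aroyl does the same to the C2 aroyl, and only the trans isomer can satisfy both. C2–H is α to a ketone and allylic to the C3=C4 enone and is easily exchanged, whereas the diarylmethine C1 is robust. The feature on which the plan rests is that C1 is bonded to C8a of ring A (ortho to C8–OMe, para to the C6 oxygen) and to C1' of ring C (ortho to C2'–OMe, para to the C4' oxygen): C1 is a latent, doubly stabilised diarylmethyl cation (a masked quinone methide) and its neighbour C2 a latent dienol carbon. Rings A and C are the same 2-methoxy-3,4-dioxygenated unit bonded to C1 through the same carbon; the compound is formally a dehydro-dimer of a chalcone, but with the ring A methoxy group at C8 and not at C5, where phenol coupling followed by Friedel–Crafts closure would put it. Sensitive groups are the two catechols and two phenols (air oxidation, phenoxide-triggered retro-Michael opening of C1–C2), the enone, the C2 centre and the dihydronaphthalene itself, which is one dehydrogenation away from a 1-arylnaphthalene. The synthesis is hard because it needs one enantiomer of a diarylmethine with two nearly identical aryl groups, the contra-thermodynamic cis C2, a pentasubstituted ring A of defined regiochemistry, and a release of six phenols that does not touch C2.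

## Retrosynthetic reasoning

**C2–H, set last.** Target 20 is traced back to its C2 epimer 18 (or any C2 mixture). No skeletal bond is cut. Both epimers give the same per-silylated dienol ether 19, and kinetic protonation of 19 anti to the pseudoaxial C1 aryl creates the cis centre in the final operation. Every earlier step is thereby free of any concern about C2.

**Six O–alkyl bonds.** Hexaphenol 18 comes from the hexa-isopropyl ether 17. Isopropyl ethers survive organolithiums, base and catalytic acid, direct ortho-lithiation poorly, and can be removed by a Lewis acid in the presence of the two methyl ethers.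

**C1–C2 of ring B (key disconnection).** Cutting the bond between the two stereocentres of 17 opens ring B to the acyclic 2-arylidene-1,4-diketone 15. In 15, C1 carries a silyloxy leaving group and C2 is a CH2 group. This cut is chosen over C4–C4a or C1–C8a because a Friedel–Crafts closure there would have to choose between ring positions (this is what misplaces the methoxy group in the biomimetic route). Here ring A already carries both C1 and C4, so no regiochemical choice remains. The only stereocentre of 15 is the carbinol carbon; it is racemic and is erased on ionisation to the cation–dienol 16. The forward reaction must select one face of a planar cation with a chiral counter-anion and close a six-membered ring.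

**C3=C4.** Enone 15 is cut at the double bond into aldehyde 10 and the symmetric 1,4-diketone 13 (via aldol adduct 14). Diketone 13 delivers C2, C3 and both aroyl groups in one piece. The forward step must be a mono-condensation giving the E alkene, which places C2 cis to ring A.

**C2–C3.** Diketone 13 is cut between its two α-carbons, centres of like polarity, into two molecules of ketone 11. The forward step is an oxidative homocoupling of two molecules of enolate 12.

**C8a–C1.** Aldehyde 10 is cut between ring A and the carbinol carbon into an aryl anion at C8a (aryllithium 7, made from the transient imine 6 of aldehyde 2) and aldehyde 5. The formyl equivalent and the methoxy group flank the metalated carbon, which fixes the C8-methoxy regiochemistry. The alkoxide 8 is capped as a silyl ether (9) so that no lactol forms and a leaving group is in place for the key step.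

**O-alkylations.** Aldehyde 2 comes from commercial 1. Aldehyde 5 comes from commercial 3 by way of 4; the formyl-chelated 2-OH reacts last and takes the methyl group.

## Alternatives that were turned down

Alternative 1: biomimetic oxidative dimerisation (the textbook route).
- Disconnection: C2–C3 and C1–C8a.
- Forward key step: one-electron oxidation (chemical oxidant or laccase/peroxidase) of two molecules of licochalcone B A1, α,α'-coupling, then quinone methide Friedel–Crafts closure.
- Why turned down: the ring that closes is bonded to C4 through its C1' and can only cyclise through C6', its single free ortho position. The methoxy group therefore ends at C5 and the product is the regioisomer A2, not 20. In addition, C6' is para to the central, twisted oxygen and is a poor nucleophile, so ipso attack and C–O coupling would compete. The product would be racemic, and the equilibrating conditions favour the trans isomer. It is a one-step route to the wrong constitution.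

Alternative 2: photochemical 6π-electrocyclisation with [1,5]-hydrogen shift.
- Disconnection: C1–C8a.
- Forward key step: conrotatory photocyclisation of the (E,E)-2,3-bis(arylidene)-1,4-diketone A3, then a suprafacial hydrogen shift from C8a to C2. The attraction is that this sequence delivers H2 on the face of H1, the cis arrangement of the target.
- Why turned down: to place the methoxy group at C8, the aryl on C4 must be a 3-methoxy-4,5-dioxygenated ring that closes at C2 (next to OMe) and not at C6. The ring C aryl of the other arylidene can also close onto its own C6'. Up to three constitutional modes compete with nothing in A3 to choose between them. E/Z scrambling under light erodes the geometry. A diketone offers no tether for absolute control. The unsymmetrical A3 would also need two separate condensations.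

Alternative 3: symmetric diarylmethyl unit with a desymmetrising Friedel–Crafts closure.
- Disconnection: C4–C4a and C3=C4.
- Forward key step: two molecules of aldehyde 5 are joined and a 1,2-aryl shift gives 2,2-diarylacetaldehyde A4, which is elaborated to enaminone A5. Acid then closes ring B onto C6' of one of the two identical aryl groups. The regiochemistry is automatic and both aryl rings come from 5.
- Why turned down:
  - C6' is para to the out-of-plane central alkoxy group and meta to the other two, so strong acid would be needed, and under strong acid the 1,4-diketone undergoes Paal–Knorr cyclodehydration.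
  - C1 becomes stereogenic only through the choice between two aryl groups. In A5 these are diastereotopic, because C2 is already a racemic and slowly epimerising stereocentre. A chiral catalyst would have to override substrate control for one enantiomer of A5, which is at best a kinetic resolution.
  - It is the shortest route, but its stereochemical risk is not confined to one step.

Key step: step 7

Assumption: the SMILES is read as the cis-(1R,2R) isomer; the chiral acid in step 7 is used as one enantiomer, chosen by trial for the required sense of induction at C1.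

## Route

Step 1
Reactants: 1 3,4-dihydroxy-5-methoxybenzaldehyde
Product: 2 3,4-diisopropoxy-5-methoxybenzaldehyde
Conditions: 2-bromopropane (3 equiv), K2CO3, DMF, 70 °C
Reagents that add atoms: 2-bromopropane CC(C)Br
Why: Double Williamson etherification of the catechol; the isopropyl ethers tolerate organolithiums, base and catalytic acid and are weak, bulky ortho-directing groups.

Step 2
Reactants: 3 2,3,4-trihydroxybenzaldehyde
Product: 4 2-hydroxy-3,4-diisopropoxybenzaldehyde
Conditions: 2-bromopropane (2.2 equiv), K2CO3, DMF, 50 °C
Reagents that add atoms: 2-bromopropane CC(C)Br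
Why: The 4-OH (para to the formyl group) and then the 3-OH are alkylated, while the 2-OH is held in a hydrogen bond to the formyl oxygen and should react last, so that controlled stoichiometry stops at the 3,4-diether.

Step 3
Reactants: 4 2-hydroxy-3,4-diisopropoxybenzaldehyde
Product: 5 3,4-diisopropoxy-2-methoxybenzaldehyde
Conditions: MeI, K2CO3, DMF, 40 °C
Reagents that add atoms: iodomethane CI
Why: O-Methylation of the remaining chelated phenol installs the methoxy group of ring C.

Step 4
Reactants: 2 3,4-diisopropoxy-5-methoxybenzaldehyde; 5 3,4-diisopropoxy-2-methoxybenzaldehyde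
Product: 10 2-[(tert-butyldimethylsilyloxy)(3,4-diisopropoxy-2-methoxyphenyl)methyl]-4,5-diisopropoxy-3-methoxybenzaldehyde (racemic), via imine 6 (not isolated), via ortho-lithiated imine 7 (not isolated), via lithium alkoxide 8 (not isolated), via silyl ether imine 9 (not isolated)
Conditions: c-HexNH2, 4 Å MS, toluene, 23 °C, then evaporation; n-BuLi (1.05 equiv), THF, −78 → −40 °C; 5, −78 °C; TBSOTf, −78 → 0 °C; aq. AcOH/NaOAc, 23 °C
Reagents that add atoms: tert-butyldimethylsilyl triflate CC(C)(C)[Si](C)(C)OS(=O)(=O)C(F)(F)F; water O
Why: Directed ortho-lithiation of a benzaldimine: the C–H between the imine and the methoxy group (C6 of 2) is removed (cooperative direction, while the other ortho position, C2 of 2, is shielded by its isopropoxy neighbour), and the aryllithium adds to 5 to form the C8a–C1 bond with the methoxy group next to it. The alkoxide is capped as a silyl ether so that hydrolysis of the imine returns a free aldehyde and not a lactol; the new carbinol centre is racemic, which is of no consequence because it becomes planar in step 7.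

Step 5
Reactants: 11 1-(4-isopropoxyphenyl)ethanone (2 equiv)
Product: 13 1,4-bis(4-isopropoxyphenyl)butane-1,4-dione, via lithium enolate 12 (not isolated)
Conditions: LiN(i-Pr)2 (1.05 equiv per ketone), THF, −78 °C; CuCl2 (1.1 equiv per ketone), DMF, −78 → 23 °C
Reagents that add atoms: 1-(4-isopropoxyphenyl)ethanone (the second molecule of 11) CC(=O)c1ccc(OC(C)C)cc1
Why: Two molecules of 11 are converted into enolate 12, and oxidative homocoupling by divalent copper (one-electron oxidation of each enolate, then C–C bond formation between the two methyl-derived α-carbons) joins two centres of like polarity. The product is the symmetric 1,4-diketone, which holds all carbon and oxygen atoms of both ketone molecules and supplies C2, C3 and both aroyl groups.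

Step 6
Reactants: 10 2-[(tert-butyldimethylsilyloxy)(3,4-diisopropoxy-2-methoxyphenyl)methyl]-4,5-diisopropoxy-3-methoxybenzaldehyde; 13 1,4-bis(4-isopropoxyphenyl)butane-1,4-dione
Product: 15 (E)-2-{[2-((tert-butyldimethylsilyloxy)(3,4-diisopropoxy-2-methoxyphenyl)methyl)-4,5-diisopropoxy-3-methoxyphenyl]methylidene}-1,4-bis(4-isopropoxyphenyl)butane-1,4-dione (racemic), via aldol adduct 14 (not isolated)
Conditions: 13 (2.5 equiv), KOH (0.5 equiv), EtOH/THF, 23 → 45 °C
Reagents that add atoms: none
Why: Claisen–Schmidt condensation at one of the two equivalent CH2 groups of 13; E1cB dehydration should give the more stable E alkene (ring A trans to the C3 aroyl group and cis to C2H2), the geometry that ring closure needs. The excess of 13 suppresses a second condensation, and the silyl ether is stable to the base.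

Step 7
Reactants: 15 (E)-2-{[2-((tert-butyldimethylsilyloxy)(3,4-diisopropoxy-2-methoxyphenyl)methyl)-4,5-diisopropoxy-3-methoxyphenyl]methylidene}-1,4-bis(4-isopropoxyphenyl)butane-1,4-dione
Product: 17 [(1R,2S)-1-(3,4-diisopropoxy-2-methoxyphenyl)-6,7-diisopropoxy-8-methoxy-1,2-dihydronaphthalene-2,3-diyl]bis[(4-isopropoxyphenyl)methanone] (trans expected), via dienol diarylmethyl cation 16 (not isolated)
Conditions: 3,3'-bis(2,4,6-triisopropylphenyl)-1,1'-binaphthyl-2,2'-diyl N-(trifluoromethylsulfonyl)phosphoramidate (10 mol%, enantiomer chosen for the 1R configuration of 17), 5 Å MS, toluene, −40 → 0 °C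
Reagents that add atoms: none
Why: Proposed new method: the acid protonates the silyl ether of 15, tert-butyldimethylsilanol leaves, and the diarylmethyl cation (stabilised by ortho-OMe and para-alkoxy groups on rings A and C) forms as an ion pair with the chiral phosphoramidate, while the C2 ketone, whose CH2 is activated by the carbonyl and by C3=C4, tautomerises to the dienol 16. The anion hydrogen-bonds the enol O–H and covers one face of the planar cation, so C2 attacks C1 from one enantiotopic face; both enantiomers of 15 pass through the same cation, which makes the step stereoconvergent. Ring B closes through the C1–C2 bond in a six-membered 6-(enolexo)-exo-trig mode, which the E alkene allows by holding C2 cis to ring A. C1 is set by the catalyst; C2 is expected trans to the C1 aryl, because a half-chair transition state with both groups pseudoaxial avoids the peri contact with C8–OMe and the A(1,2) strain between the aroyl groups, but this outcome is not critical since C2 is reset in step 9. The closest known reaction types are chiral phosphoric acid catalysed additions of enols and enamides to quinone methides and indolylmethyl cations generated in situ from diarylmethanols, and amine-catalysed α-alkylations of carbonyl compounds with benzhydryl cations. The step needs C- over O-alkylation (O-attack would give an eight-membered ring), ring closure faster than acid-induced isomerisation of the 2-arylidene-1,4-diketone to a furan, and kinetic control without re-ionisation of the product (low temperature, catalytic acid); C1 has no β-hydrogen, so elimination cannot compete.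

Step 8
Reactants: 17 [(1R,2S)-1-(3,4-diisopropoxy-2-methoxyphenyl)-6,7-diisopropoxy-8-methoxy-1,2-dihydronaphthalene-2,3-diyl]bis[(4-isopropoxyphenyl)methanone]
Product: 18 [(1R,2S)-1-(3,4-dihydroxy-2-methoxyphenyl)-6,7-dihydroxy-8-methoxy-1,2-dihydronaphthalene-2,3-diyl]bis[(4-hydroxyphenyl)methanone]
Conditions: BCl3 (12 equiv), CH2Cl2, −78 → 0 °C; MeOH, −78 °C; argon
Reagents that add atoms: none
Why: Lewis-acid dealkylation of aryl isopropyl ethers (O-complexation, loss of the secondary alkyl group as 2-chloropropane), a reaction that is known to spare aryl methyl ethers. Any epimerisation at C2 under these conditions is without consequence, because C2 is set in step 9.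

Step 9
Reactants: 18 [(1R,2S)-1-(3,4-dihydroxy-2-methoxyphenyl)-6,7-dihydroxy-8-methoxy-1,2-dihydronaphthalene-2,3-diyl]bis[(4-hydroxyphenyl)methanone]
Product: 20 [(1R,2R)-1-(3,4-dihydroxy-2-methoxyphenyl)-6,7-dihydroxy-8-methoxy-1,2-dihydronaphthalene-2,3-diyl]bis[(4-hydroxyphenyl)methanone], via per-silylated dienol ether 19 (not isolated)
Conditions: TMSOTf (10 equiv), Et3N (12 equiv), CH2Cl2, 0 °C; then Et3N·3HF, THF, −78 → −20 °C; pH 5 buffer, 0 °C; argon
Reagents that add atoms: none
Why: Soft enolisation (silyl triflate, tertiary amine) removes the only enolisable proton, C2–H, so both C2 epimers of 18 converge on the same dienol ether 19 while the phenols are masked. In 19 the C1 aryl is pseudoaxial (A(1,3) strain with the exocyclic enol ether, peri contact with C8–OMe) and shields one face of C2; fluoride-induced desilylation in the presence of a proton source should protonate the dienolate kinetically at the α-carbon C2 from the open face, which places the aroyl group cis to the aryl group (kinetic ketonisation to the less stable epimer). The aryl silyl ethers fall under the same buffered conditions, so the labile cis centre is made in the last operation.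

## Compound list

1 | 3,4-dihydroxy-5-methoxybenzaldehyde | COc1cc(C=O)cc(O)c1O | starting material
2 | 3,4-diisopropoxy-5-methoxybenzaldehyde | COc1cc(C=O)cc(OC(C)C)c1OC(C)C | intermediate
3 | 2,3,4-trihydroxybenzaldehyde | O=Cc1ccc(O)c(O)c1O | starting material
4 | 2-hydroxy-3,4-diisopropoxybenzaldehyde | O=Cc1ccc(OC(C)C)c(OC(C)C)c1O | intermediate
5 | 3,4-diisopropoxy-2-methoxybenzaldehyde | COc1c(C=O)ccc(OC(C)C)c1OC(C)C | intermediate
6 | (E)-N-cyclohexyl-1-(3,4-diisopropoxy-5-methoxyphenyl)methanimine | COc1cc(/C=N/C2CCCCC2)cc(OC(C)C)c1OC(C)C | intermediate (not isolated)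
7 | {2-[(E)-(cyclohexylimino)methyl]-4,5-diisopropoxy-6-methoxyphenyl}lithium | COc1c([Li])c(/C=N/C2CCCCC2)cc(OC(C)C)c1OC(C)C | intermediate (not isolated)
8 | lithium {2-[(E)-(cyclohexylimino)methyl]-4,5-diisopropoxy-6-methoxyphenyl}(3,4-diisopropoxy-2-methoxyphenyl)methanolate (racemic) | COc1c(C(O[Li])c2ccc(OC(C)C)c(OC(C)C)c2OC)c(/C=N/C2CCCCC2)cc(OC(C)C)c1OC(C)C | intermediate (not isolated)
9 | tert-butyldimethylsilyl ether of 8, (E)-N-cyclohexyl imine (racemic) | COc1c(C(O[Si](C)(C)C(C)(C)C)c2ccc(OC(C)C)c(OC(C)C)c2OC)c(/C=N/C2CCCCC2)cc(OC(C)C)c1OC(C)C | intermediate (not isolated)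
10 | 2-[(tert-butyldimethylsilyloxy)(3,4-diisopropoxy-2-methoxyphenyl)methyl]-4,5-diisopropoxy-3-methoxybenzaldehyde (racemic) | COc1c(C(O[Si](C)(C)C(C)(C)C)c2ccc(OC(C)C)c(OC(C)C)c2OC)c(C=O)cc(OC(C)C)c1OC(C)C | intermediate
11 | 1-(4-isopropoxyphenyl)ethanone | CC(=O)c1ccc(OC(C)C)cc1 | starting material
12 | lithium 1-(4-isopropoxyphenyl)ethenolate | [Li]OC(=C)c1ccc(OC(C)C)cc1 | intermediate (not isolated)
13 | 1,4-bis(4-isopropoxyphenyl)butane-1,4-dione | CC(C)Oc1ccc(cc1)C(=O)CCC(=O)c1ccc(OC(C)C)cc1 | intermediate
14 | 2-{hydroxy[2-((tert-butyldimethylsilyloxy)(3,4-diisopropoxy-2-methoxyphenyl)methyl)-4,5-diisopropoxy-3-methoxyphenyl]methyl}-1,4-bis(4-isopropoxyphenyl)butane-1,4-dione (mixture of diastereomers) | COc1c(C(O[Si](C)(C)C(C)(C)C)c2ccc(OC(C)C)c(OC(C)C)c2OC)c(C(O)C(CC(=O)c2ccc(OC(C)C)cc2)C(=O)c2ccc(OC(C)C)cc2)cc(OC(C)C)c1OC(C)C | intermediate (not isolated)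
15 | (E)-2-{[2-((tert-butyldimethylsilyloxy)(3,4-diisopropoxy-2-methoxyphenyl)methyl)-4,5-diisopropoxy-3-methoxyphenyl]methylidene}-1,4-bis(4-isopropoxyphenyl)butane-1,4-dione (racemic at the silyloxy carbon) | COc1c(C(O[Si](C)(C)C(C)(C)C)c2ccc(OC(C)C)c(OC(C)C)c2OC)c(/C=C(\CC(=O)c2ccc(OC(C)C)cc2)C(=O)c2ccc(OC(C)C)cc2)cc(OC(C)C)c1OC(C)C | intermediate
16 | diarylmethyl cation of 15 with the C2 ketone as its dienol (ion pair with the catalyst anion) | COc1c([CH+]c2ccc(OC(C)C)c(OC(C)C)c2OC)c(/C=C(\C=C(O)c2ccc(OC(C)C)cc2)C(=O)c2ccc(OC(C)C)cc2)cc(OC(C)C)c1OC(C)C | intermediate (not isolated)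
17 | [(1R,2S)-1-(3,4-diisopropoxy-2-methoxyphenyl)-6,7-diisopropoxy-8-methoxy-1,2-dihydronaphthalene-2,3-diyl]bis[(4-isopropoxyphenyl)methanone] (trans) | COc1c([C@@H]2c3c(cc(OC(C)C)c(OC(C)C)c3OC)C=C(C(=O)c3ccc(OC(C)C)cc3)[C@H]2C(=O)c2ccc(OC(C)C)cc2)ccc(OC(C)C)c1OC(C)C | intermediate
18 | [(1R,2S)-1-(3,4-dihydroxy-2-methoxyphenyl)-6,7-dihydroxy-8-methoxy-1,2-dihydronaphthalene-2,3-diyl]bis[(4-hydroxyphenyl)methanone] (trans, C2 epimer of the target) | COc1c([C@@H]2c3c(cc(O)c(O)c3OC)C=C(C(=O)c3ccc(O)cc3)[C@H]2C(=O)c2ccc(O)cc2)ccc(O)c1O | intermediate
19 | heptakis(trimethylsilyl) derivative of 18: six aryl silyl ethers and the C2 exocyclic silyl dienol ether, C1 configuration unchanged, enol ether geometry not defined | COc1c([C@@H]2c3c(cc(O[Si](C)(C)C)c(O[Si](C)(C)C)c3OC)C=C(C(=O)c3ccc(O[Si](C)(C)C)cc3)C2=C(O[Si](C)(C)C)c2ccc(O[Si](C)(C)C)cc2)ccc(O[Si](C)(C)C)c1O[Si](C)(C)C | intermediate (not isolated)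
20 | [(1R,2R)-1-(3,4-dihydroxy-2-methoxyphenyl)-6,7-dihydroxy-8-methoxy-1,2-dihydronaphthalene-2,3-diyl]bis[(4-hydroxyphenyl)methanone] (cis), CNP0335881.1 | COc1c([C@@H]2c3c(cc(O)c(O)c3OC)C=C(C(=O)c3ccc(O)cc3)[C@@H]2C(=O)c2ccc(O)cc2)ccc(O)c1O | target

## Step count and risks

Total step count: 9. Longest linear sequence: 7 steps (3 → 4 → 5 → 10 → 15 → 17 → 18 → 20); the branches from 1 (step 1) and from 11 (step 5) join in steps 4 and 6.

**Step 7 (key step, proposed new method).** What may go wrong:
- poor enantiofacial discrimination at the cation, because the electrophile has no hydrogen-bond handle and the ion pair may be loose;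
- slow enolisation, which would leave time for acid-induced isomerisation of the arylidene diketone towards a furan;
- re-ionisation of the product C1–C2 bond, which would erode the enantiomeric purity.

Fallback with known chemistry: from 15, ring closure with an achiral acid (BF3·OEt2, CH2Cl2, −78 °C) gives the racemate, that is 17 together with its enantiomer [(1S,2R)-1-(3,4-diisopropoxy-2-methoxyphenyl)-6,7-diisopropoxy-8-methoxy-1,2-dihydronaphthalene-2,3-diyl]bis[(4-isopropoxyphenyl)methanone] F1. Preparative chromatography on a chiral stationary phase separates the two and returns to 17.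

**Step 4.** What may go wrong:
- addition of n-BuLi to the C=N bond in place of deprotonation;
- lithiation at the other ortho position (C2 of 2), next to the isopropoxy group;
- incomplete O-silylation, after which the product would close to a lactol.

Fallback: from 2, oxidation with NaClO2 gives 3,4-diisopropoxy-5-methoxybenzoic acid F2, and coupling with diethylamine gives N,N-diethyl-3,4-diisopropoxy-5-methoxybenzamide F3. The tertiary amide is a stronger director that cannot suffer addition. Ortho-lithiation of F3 between the amide and the methoxy group (s-BuLi, TMEDA, THF, −78 °C), addition to 5 and silylation in the same flask (TBSOTf) give N,N-diethyl-2-[(tert-butyldimethylsilyloxy)(3,4-diisopropoxy-2-methoxyphenyl)methyl]-4,5-diisopropoxy-3-methoxybenzamide F4. Partial reduction of the amide with Cp2Zr(H)Cl returns to aldehyde 10.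

**Step 6.** What may go wrong:
- a second condensation at the remaining CH2 group;
- retro-aldol cleavage;
- base-induced migration of the new double bond out of conjugation with ring A.

Fallback: from 13, dehydrogenation with SeO2 gives (E)-1,4-bis(4-isopropoxyphenyl)but-2-ene-1,4-dione F5. Conjugate addition of Bu3P to F5 and proton shift give the stabilised ylide 1,4-bis(4-isopropoxyphenyl)-2-(tributyl-λ5-phosphanylidene)butane-1,4-dione F6. Under neutral conditions F6 olefinates aldehyde 10 in a Wittig reaction that can only occur once, and the route is rejoined at 15.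

**Step 9.** What may go wrong:
- protonation at the γ-carbon C4 in place of C2;
- insufficient facial discrimination;
- epimerisation or aerial dehydrogenation to the naphthalene during desilylation and work-up of the free polyphenol.

Fallback: the C2 centre is set on the protected compound. From 17, LiN(SiMe3)2 (THF, −78 °C) gives the lithium dienolate, lithium (1S)-configured 2-[(4-isopropoxyphenyl)oxidomethylidene] derivative of 17, F7. Inverse quench into AcOH at −78 °C gives the cis diketone [(1R,2R)-1-(3,4-diisopropoxy-2-methoxyphenyl)-6,7-diisopropoxy-8-methoxy-1,2-dihydronaphthalene-2,3-diyl]bis[(4-isopropoxyphenyl)methanone] F8. Dealkylation of F8 with BCl3 at −78 → 0 °C then leads directly to 20.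

## Further compounds

F1 | step 7 | [(1S,2R)-1-(3,4-diisopropoxy-2-methoxyphenyl)-6,7-diisopropoxy-8-methoxy-1,2-dihydronaphthalene-2,3-diyl]bis[(4-isopropoxyphenyl)methanone] (enantiomer of 17) | COc1c([C@H]2c3c(cc(OC(C)C)c(OC(C)C)c3OC)C=C(C(=O)c3ccc(OC(C)C)cc3)[C@@H]2C(=O)c2ccc(OC(C)C)cc2)ccc(OC(C)C)c1OC(C)C
F2 | step 4 | 3,4-diisopropoxy-5-methoxybenzoic acid | COc1cc(C(=O)O)cc(OC(C)C)c1OC(C)C
F3 | step 4 | N,N-diethyl-3,4-diisopropoxy-5-methoxybenzamide | CCN(CC)C(=O)c1cc(OC)c(OC(C)C)c(OC(C)C)c1
F4 | step 4 | N,N-diethyl-2-[(tert-butyldimethylsilyloxy)(3,4-diisopropoxy-2-methoxyphenyl)methyl]-4,5-diisopropoxy-3-methoxybenzamide (racemic) | CCN(CC)C(=O)c1cc(OC(C)C)c(OC(C)C)c(OC)c1C(O[Si](C)(C)C(C)(C)C)c1ccc(OC(C)C)c(OC(C)C)c1OC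
F5 | step 6 | (E)-1,4-bis(4-isopropoxyphenyl)but-2-ene-1,4-dione | CC(C)Oc1ccc(cc1)C(=O)/C=C/C(=O)c1ccc(OC(C)C)cc1
F6 | step 6 | 1,4-bis(4-isopropoxyphenyl)-2-(tributyl-λ5-phosphanylidene)butane-1,4-dione | CCCCP(CCCC)(CCCC)=C(CC(=O)c1ccc(OC(C)C)cc1)C(=O)c1ccc(OC(C)C)cc1
F7 | step 9 | lithium dienolate of 17 (C2 exocyclic enolate, C1 configuration unchanged) | COc1c([C@@H]2c3c(cc(OC(C)C)c(OC(C)C)c3OC)C=C(C(=O)c3ccc(OC(C)C)cc3)C2=C(O[Li])c2ccc(OC(C)C)cc2)ccc(OC(C)C)c1OC(C)C
F8 | step 9 | [(1R,2R)-1-(3,4-diisopropoxy-2-methoxyphenyl)-6,7-diisopropoxy-8-methoxy-1,2-dihydronaphthalene-2,3-diyl]bis[(4-isopropoxyphenyl)methanone] (cis) | COc1c([C@@H]2c3c(cc(OC(C)C)c(OC(C)C)c3OC)C=C(C(=O)c3ccc(OC(C)C)cc3)[C@@H]2C(=O)c2ccc(OC(C)C)cc2)ccc(OC(C)C)c1OC(C)C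
A1 | alternative 1 | licochalcone B, (E)-3-(3,4-dihydroxy-2-methoxyphenyl)-1-(4-hydroxyphenyl)prop-2-en-1-one | COc1c(/C=C/C(=O)c2ccc(O)cc2)ccc(O)c1O
A2 | alternative 1 | trans-[1-(3,4-dihydroxy-2-methoxyphenyl)-6,7-dihydroxy-5-methoxy-1,2-dihydronaphthalene-2,3-diyl]bis[(4-hydroxyphenyl)methanone] (racemic; the (1S,2S) enantiomer is drawn) | COc1c([C@@H]2c3cc(O)c(O)c(OC)c3C=C(C(=O)c3ccc(O)cc3)[C@H]2C(=O)c2ccc(O)cc2)ccc(O)c1O
A3 | alternative 2 | (2E,3E)-2-[(3,4-diisopropoxy-2-methoxyphenyl)methylidene]-3-[(3,4-diisopropoxy-5-methoxyphenyl)methylidene]-1,4-bis(4-isopropoxyphenyl)butane-1,4-dione | COc1c(/C=C(/C(=O)c2ccc(OC(C)C)cc2)\C(=C/c2cc(OC)c(OC(C)C)c(OC(C)C)c2)C(=O)c2ccc(OC(C)C)cc2)ccc(OC(C)C)c1OC(C)C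
A4 | alternative 3 | 2,2-bis(3,4-diisopropoxy-2-methoxyphenyl)acetaldehyde | O=CC(c1ccc(OC(C)C)c(OC(C)C)c1OC)c1ccc(OC(C)C)c(OC(C)C)c1OC
A5 | alternative 3 | (E)-2-[bis(3,4-diisopropoxy-2-methoxyphenyl)methyl]-3-[(dimethylamino)methylidene]-1,4-bis(4-isopropoxyphenyl)butane-1,4-dione (racemic at C2) | CN(C)/C=C(/C(=O)c1ccc(OC(C)C)cc1)C(C(=O)c1ccc(OC(C)C)cc1)C(c1ccc(OC(C)C)c(OC(C)C)c1OC)c1ccc(OC(C)C)c(OC(C)C)c1OC
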